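## Retrosynthetic overview

1. The aminoquinone comes from 2-hydroxy-5-methoxyquinone 25 and 3-methylbutan-1-amine (vinylogous ester to vinylogous amide); 25 comes from tetramethoxyarene 23 by oxidative demethylation and selective hydrolysis.
2. 23 comes from lithiated 1,2,4,5-tetramethoxybenzene and (E)-allylic bromide 20; the (E)-trisubstituted alkene comes from Zr-catalysed carboalumination of terminal alkyne 16.
3. Enyne 16 comes from alkynyl ketone 15 by methylenation; 15 comes from Eschenmoser–Tanabe fragmentation of the epoxide of octalone 12, where the trans relation of the two methyls is set thermodynamically.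
4. 12 comes from achiral triketone 3: ketoreductase desymmetrisation sets the quaternary centre, then C-methylation, aldol closure and dehydration/hydrogenation remove the carbinol oxygen.
5. Ring order: the cyclohexane is bought (dione 1); a temporary pyran ketal (steps 2–3) and a temporary enone ring A (closed in step 5, reopened in step 9) are used; the quinone ring is bought as arene 21 and oxidised last.

Assumption: a Prelog-type ketoreductase that reduces one ring carbonyl of 3 with (2S,3S) selectivity, as reported for whole-cell yeast reduction of this triketone, can be found in a commercial screening panel. The yeast precedent is recalled from the literature, and nothing in this route has been run.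

## Route

Step 1
Reactants: 1 2-methylcyclohexane-1,3-dione; 2 but-3-en-2-one
Product: 3 2-methyl-2-(3-oxobutyl)cyclohexane-1,3-dione
Conditions: Et3N (cat.), neat, rt
Reagents that add atoms: none
Why: Michael addition of the acidic cyclic 1,3-dione to the enone gives C-alkylation only, and no stereocentre arises because the two ring carbonyls stay enantiotopic.

Step 2
Reactants: 3 2-methyl-2-(3-oxobutyl)cyclohexane-1,3-dione
Product: 5 (4aS,8aS)-2-hydroxy-2,4a-dimethyl-octahydro-5H-chromen-5-one (cis-fused cyclic hemiketal; anomer mixture), via hydroxy diketone 4 (not isolated)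
Conditions: ketoreductase (NADPH-dependent), NADP+ (cat.), i-PrOH (10% v/v), phosphate buffer pH 7.0, 30 °C
Reagents that add atoms: none
Why: Enzymatic desymmetrising carbonyl reduction delivers hydride to one enantiotopic ring carbonyl, fixing the 3S carbinol and the 2S quaternary centre in one event; the hydroxyl, cis to the side chain, then closes onto the side-chain ketone.

Step 3
Reactants: 5 cyclic hemiketal
Product: 6 (4aS,8aS)-2-methoxy-2,4a-dimethyl-octahydro-5H-chromen-5-one (anomer mixture)
Conditions: MeOH, PPTS (cat.), rt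
Reagents that add atoms: methanol CO
Why: Acid-catalysed acetal exchange (Fischer-type) turns the hemiketal into a mixed methyl ketal that masks both the hydroxyl and the side-chain ketone, leaving only the hindered ring ketone free.

Step 4
Reactants: 6 bicyclic methyl ketal
Product: 8 (4aS,8aS)-2-methoxy-2,4a,6-trimethyl-octahydro-5H-chromen-5-one (C6 epimers), via lithium enolate 7 (not isolated)
Conditions: LiN(i-Pr)2, THF, −78 °C; MeI, −78 to 0 °C
Reagents that add atoms: iodomethane CI
Why: Kinetic enolate alkylation can only occur at C6 because the other α-carbon is quaternary; the new methyl centre forms unselectively and is corrected in step 5.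

Step 5
Reactants: 8 methylated bicyclic ketal
Product: 10 (4aR,5S,8R)-5-hydroxy-4a,8-dimethyl-4,4a,5,6,7,8-hexahydronaphthalen-2(3H)-one, via hydroxy diketone 9 (not isolated)
Conditions: 1 M HCl, THF, rt; then pyrrolidine (0.3 equiv), AcOH (0.3 equiv), toluene, 90 °C
Reagents that add atoms: water O
Why: Ketal hydrolysis frees the 1,5-diketone, amine-catalysed intramolecular aldol condensation (second half of a Robinson annulation) closes ring A, and the C8 methyl, epimerisable through the dienamine/dienol, settles equatorial and trans to the axial angular methyl (the preference that makes 6α-methyl steroid enones the stable epimers).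

Step 6
Reactants: 10 hydroxy octalone
Product: 11 (4aS,8R)-4a,8-dimethyl-4,4a,7,8-tetrahydronaphthalen-2(3H)-one
Conditions: POCl3, pyridine, 80 °C
Reagents that add atoms: none
Why: E2 dehydration of the dichlorophosphate works because the C5 oxygen is axial and antiperiplanar to the axial C6 hydrogen, and the quaternary C4a allows only one alkene regioisomer; no stereocentre is touched.

Step 7
Reactants: 11 dienone
Product: 12 (4aR,8R)-4a,8-dimethyl-4,4a,5,6,7,8-hexahydronaphthalen-2(3H)-one
Conditions: H2 (1 atm), RhCl(PPh3)3 (5 mol%), benzene/EtOH 1:1, rt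
Reagents that add atoms: none
Why: Homogeneous hydrogenation with RhCl(PPh3)3 reduces the isolated cis-disubstituted alkene and leaves the conjugated trisubstituted enone alone, completing removal of the carbinol oxygen.

Step 8
Reactants: 12 trans-dimethyl octalone
Product: 13 (4aR,8R)-1,8a-epoxy-4a,8-dimethyl-octahydronaphthalen-2(1H)-one (epoxide diastereomers)
Conditions: 30% aq. H2O2, NaOH (cat.), MeOH, 0 °C to rt
Reagents that add atoms: hydrogen peroxide OO
Why: Weitz–Scheffer nucleophilic epoxidation of the enone; the two new epoxide centres are destroyed in step 9, so their configuration does not matter.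

Step 9
Reactants: 13 epoxy ketone
Product: 15 (2R,6R)-2-(but-3-yn-1-yl)-2,6-dimethylcyclohexan-1-one, via epoxy tosylhydrazone 14 (not isolated)
Conditions: TsNHNH2, AcOH/CH2Cl2 1:1, −20 °C to rt
Reagents that add atoms: none
Why: Eschenmoser–Tanabe fragmentation opens ring A into a ring ketone and a terminal alkyne with loss of N2 and sulfinate, keeping all carbons; the mild acid does not epimerise the α-methyl centre.

Step 10
Reactants: 15 alkynyl ketone
Product: 16 (1R,3R)-1-(but-3-yn-1-yl)-1,3-dimethyl-2-methylidenecyclohexane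
Conditions: Zn, CH2Br2, TiCl4, THF/CH2Cl2, 0 °C to rt
Reagents that add atoms: dibromomethane BrCBr
Why: Lombardo methylenation uses a non-basic gem-dimetallic reagent, so the hindered, epimerisable ketone becomes the exocyclic alkene without loss of the C6 configuration, and the terminal alkyne is tolerated.

Step 11
Reactants: 16 enyne
Product: 19 (2E)-5-[(1R,3R)-1,3-dimethyl-2-methylidenecyclohexyl]-3-methylpent-2-en-1-ol, via alkenylalane 17 (not isolated), via lithium alanate 18 (not isolated)
Conditions: Me3Al, Cp2ZrCl2 (25 mol%), CH2Cl2, 0 °C to rt; then n-BuLi, THF, −78 °C; (CH2O)n, −78 °C to rt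
Reagents that add atoms: trimethylaluminium C[Al](C)C; formaldehyde (as paraformaldehyde) C=O
Why: Negishi zirconium-catalysed carboalumination adds methyl and aluminium syn across the terminal alkyne (methyl to the internal carbon), and the alanate is hydroxymethylated with retention, giving the E alkene; the 1,1-disubstituted alkene is inert.

Step 12
Reactants: 19 allylic alcohol
Product: 20 (1R,3R)-1-[(3E)-5-bromo-3-methylpent-3-en-1-yl]-1,3-dimethyl-2-methylidenecyclohexane
Conditions: CBr4, PPh3, CH2Cl2, 0 °C
Reagents that add atoms: tetrabromomethane BrC(Br)(Br)Br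
Why: Appel bromination of a primary allylic alcohol proceeds by SN2 at low temperature without allylic transposition or loss of alkene geometry.

Step 13
Reactants: 20 allylic bromide; 21 1,2,4,5-tetramethoxybenzene
Product: 23 3-[(2E)-5-((1R,3R)-1,3-dimethyl-2-methylidenecyclohexyl)-3-methylpent-2-en-1-yl]-1,2,4,5-tetramethoxybenzene, via aryllithium 22 (not isolated)
Conditions: 21 (1.5 equiv), n-BuLi, TMEDA, THF, 0 °C; then 20, −78 °C to rt
Reagents that add atoms: none
Why: Directed ortho-lithiation between two methoxy groups, then SN2 alkylation at the primary allylic bromide (SN2' is disfavoured at the fully substituted γ-carbon), with the E geometry kept.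

Step 14
Reactants: 23 tetramethoxyarene
Product: 24 2,5-dimethoxy-3-[(2E)-5-((1R,3R)-1,3-dimethyl-2-methylidenecyclohexyl)-3-methylpent-2-en-1-yl]cyclohexa-2,5-diene-1,4-dione
Conditions: (NH4)2Ce(NO3)6, MeCN/H2O 2:1, 0 °C
Reagents that add atoms: water O
Why: Oxidative demethylation of the para-dimethoxy pair gives the p-quinone; the substitution pattern allows only one p-quinone, and the isolated alkenes survive the short cold reaction.

Step 15
Reactants: 24 dimethoxyquinone
Product: 25 2-hydroxy-5-methoxy-3-[(2E)-5-((1R,3R)-1,3-dimethyl-2-methylidenecyclohexyl)-3-methylpent-2-en-1-yl]cyclohexa-2,5-diene-1,4-dione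
Conditions: KOH, MeOH/H2O, 0 °C to rt; then 1 M HCl
Reagents that add atoms: potassium hydroxide [K+].[OH-]
Why: Addition–elimination of hydroxide at the methoxy carbon flanked by the side chain (its methoxy is twisted out of conjugation, so it is the less stabilised vinylogous ester); the resulting hydroxyquinone anion resists a second hydrolysis.

Step 16
Reactants: 25 hydroxy methoxy quinone; 26 3-methylbutan-1-amine
Product: 27 metachromin H
Conditions: 26 (3 equiv), EtOH, rt
Reagents that add atoms: none
Why: Addition–elimination of the primary amine at C5 converts the remaining vinylogous ester into the vinylogous amide, while the deprotonated 2-hydroxy vinylogous acid is unreactive, so only the methoxy group is replaced.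

## Compound list

1 | 2-methylcyclohexane-1,3-dione | CC1C(=O)CCCC1=O | starting material
2 | but-3-en-2-one (methyl vinyl ketone) | C=CC(C)=O | starting material
3 | 2-methyl-2-(3-oxobutyl)cyclohexane-1,3-dione | CC(=O)CCC1(C)C(=O)CCCC1=O | intermediate
4 | (2S,3S)-3-hydroxy-2-methyl-2-(3-oxobutyl)cyclohexan-1-one | CC(=O)CC[C@]1(C)C(=O)CCC[C@@H]1O | intermediate
5 | (4aS,8aS)-2-hydroxy-2,4a-dimethyl-octahydro-5H-chromen-5-one (cyclic hemiketal of 4, anomer mixture) | CC1(O)CC[C@]2(C)C(=O)CCC[C@@H]2O1 | intermediate
6 | (4aS,8aS)-2-methoxy-2,4a-dimethyl-octahydro-5H-chromen-5-one (anomer mixture) | COC1(C)CC[C@]2(C)C(=O)CCC[C@@H]2O1 | intermediate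
7 | lithium enolate of 6 | COC1(C)CC[C@]2(C)C([O-])=CCC[C@@H]2O1.[Li+] | intermediate
8 | (4aS,8aS)-2-methoxy-2,4a,6-trimethyl-octahydro-5H-chromen-5-one (C6 epimers) | COC1(C)CC[C@]2(C)C(=O)C(C)CC[C@@H]2O1 | intermediate
9 | (2S,3S)-3-hydroxy-2,6-dimethyl-2-(3-oxobutyl)cyclohexan-1-one (C6 epimers) | CC(=O)CC[C@]1(C)C(=O)C(C)CC[C@@H]1O | intermediate
10 | (4aR,5S,8R)-5-hydroxy-4a,8-dimethyl-4,4a,5,6,7,8-hexahydronaphthalen-2(3H)-one | O=C1CC[C@@]2(C)[C@@H](O)CC[C@@H](C)C2=C1 | intermediate
11 | (4aS,8R)-4a,8-dimethyl-4,4a,7,8-tetrahydronaphthalen-2(3H)-one | O=C1CC[C@@]2(C)C=CC[C@@H](C)C2=C1 | intermediate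
12 | (4aR,8R)-4a,8-dimethyl-4,4a,5,6,7,8-hexahydronaphthalen-2(3H)-one | O=C1CC[C@@]2(C)CCC[C@@H](C)C2=C1 | intermediate
13 | (4aR,8R)-1,8a-epoxy-4a,8-dimethyl-octahydronaphthalen-2(1H)-one (epoxide diastereomers) | O=C1CC[C@@]2(C)CCC[C@@H](C)C23OC13 | intermediate
14 | p-toluenesulfonylhydrazone of 13 | Cc1ccc(cc1)S(=O)(=O)NN=C1CC[C@@]2(C)CCC[C@@H](C)C23OC13 | intermediate
15 | (2R,6R)-2-(but-3-yn-1-yl)-2,6-dimethylcyclohexan-1-one | C#CCC[C@@]1(C)CCC[C@@H](C)C1=O | intermediate
16 | (1R,3R)-1-(but-3-yn-1-yl)-1,3-dimethyl-2-methylidenecyclohexane | C=C1[C@H](C)CCC[C@]1(C)CCC#C | intermediate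
17 | [(1E)-4-((1R,3R)-1,3-dimethyl-2-methylidenecyclohexyl)-2-methylbut-1-en-1-yl]dimethylalane | C=C1[C@H](C)CCC[C@]1(C)CC/C(C)=C/[Al](C)C | intermediate
18 | lithium butyl[(1E)-4-((1R,3R)-1,3-dimethyl-2-methylidenecyclohexyl)-2-methylbut-1-en-1-yl]dimethylalanate | C=C1[C@H](C)CCC[C@]1(C)CC/C(C)=C/[Al-](C)(C)CCCC.[Li+] | intermediate
19 | (2E)-5-[(1R,3R)-1,3-dimethyl-2-methylidenecyclohexyl]-3-methylpent-2-en-1-ol | C=C1[C@H](C)CCC[C@]1(C)CC/C(C)=C/CO | intermediate
20 | (1R,3R)-1-[(3E)-5-bromo-3-methylpent-3-en-1-yl]-1,3-dimethyl-2-methylidenecyclohexane | C=C1[C@H](C)CCC[C@]1(C)CC/C(C)=C/CBr | intermediate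
21 | 1,2,4,5-tetramethoxybenzene | COc1cc(OC)c(OC)cc1OC | starting material
22 | (2,3,5,6-tetramethoxyphenyl)lithium | [Li]c1c(OC)c(OC)cc(OC)c1OC | intermediate
23 | 3-[(2E)-5-((1R,3R)-1,3-dimethyl-2-methylidenecyclohexyl)-3-methylpent-2-en-1-yl]-1,2,4,5-tetramethoxybenzene | C=C1[C@H](C)CCC[C@]1(C)CC/C(C)=C/Cc1c(OC)c(OC)cc(OC)c1OC | intermediate
24 | 2,5-dimethoxy-3-[(2E)-5-((1R,3R)-1,3-dimethyl-2-methylidenecyclohexyl)-3-methylpent-2-en-1-yl]cyclohexa-2,5-diene-1,4-dione | C=C1[C@H](C)CCC[C@]1(C)CC/C(C)=C/CC1=C(OC)C(=O)C=C(OC)C1=O | intermediate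
25 | 2-hydroxy-5-methoxy-3-[(2E)-5-((1R,3R)-1,3-dimethyl-2-methylidenecyclohexyl)-3-methylpent-2-en-1-yl]cyclohexa-2,5-diene-1,4-dione | C=C1[C@H](C)CCC[C@]1(C)CC/C(C)=C/CC1=C(O)C(=O)C=C(OC)C1=O | intermediate
26 | 3-methylbutan-1-amine | CC(C)CCN | starting material
27 | metachromin H | C=C1[C@H](C)CCC[C@]1(C)CC/C(C)=C/CC1=C(O)C(=O)C=C(NCCC(C)C)C1=O | target

## Summary

Total step count: 16. Longest linear sequence: 16 steps (from 1; arene 21 and amine 26 are used as bought).

Three steps most likely to fail:

Step 2 (the ketoreductase may prefer the unhindered side-chain methyl ketone or give the wrong diastereomer). Fallback, setting out from 3 and returning at 6: mask the competing carbonyl first with 1,2-bis(trimethylsilyloxy)ethane and catalytic Me3SiOTf in CH2Cl2 at −78 °C, which ketalises only the unhindered methyl ketone and gives 2-methyl-2-[2-(2-methyl-1,3-dioxolan-2-yl)ethyl]cyclohexane-1,3-dione F1. The same ketoreductase/NADP+/i-PrOH system then acts on a plain 2,2-dialkyl 1,3-dione, the classic substrate type for this desymmetrisation, and gives (2S,3S)-3-hydroxy-2-methyl-2-[2-(2-methyl-1,3-dioxolan-2-yl)ethyl]cyclohexan-1-one F2. PPTS in MeOH transketalises F2 onto the cis hydroxyl to give 6.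

Step 8 (the enone β-carbon sits between a quaternary and a tertiary carbon, so nucleophilic epoxidation may be sluggish). Fallback, setting out from 12 and returning at 16, bypassing steps 8–10: ozonolysis (O3, CH2Cl2/MeOH, −78 °C; then H2O2, HCO2H) cleaves the enone and excises C1 to give 3-[(1R,3R)-1,3-dimethyl-2-oxocyclohexyl]propanoic acid F3. Me3SiCHN2 in MeOH/toluene gives methyl 3-[(1R,3R)-1,3-dimethyl-2-oxocyclohexyl]propanoate F4. The Zn/CH2Br2/TiCl4 methylenation, to which esters are inert, gives methyl 3-[(1R,3R)-1,3-dimethyl-2-methylidenecyclohexyl]propanoate F5. i-Bu2AlH in CH2Cl2 at −78 °C gives 3-[(1R,3R)-1,3-dimethyl-2-methylidenecyclohexyl]propanal F6. Seyferth–Gilbert homologation with dimethyl (1-diazo-2-oxopropyl)phosphonate, K2CO3 and MeOH gives enyne 16; base is used only after the epimerisable ketone is gone.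

Step 15 (the regiochemistry of mono-hydrolysis rests on the twisted-methoxy argument and on recalled precedent in related sesquiterpene quinones; it could be unselective). Fallback, setting out from 24 and returning at 27: hydrolyse both vinylogous esters (2 M NaOH, EtOH, 60 °C; then HCl) to 2,5-dihydroxy-3-[(2E)-5-((1R,3R)-1,3-dimethyl-2-methylidenecyclohexyl)-3-methylpent-2-en-1-yl]cyclohexa-2,5-diene-1,4-dione F7. Condensation of F7 with amine 26 (EtOH, cat. AcOH, 50 °C) then occurs at the unhindered C5 vinylogous acid, next to the ring hydrogen and away from the side chain, to give 27.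

## Further compounds

F1 | step 2 | 2-methyl-2-[2-(2-methyl-1,3-dioxolan-2-yl)ethyl]cyclohexane-1,3-dione | CC1(CCC2(C)C(=O)CCCC2=O)OCCO1
F2 | step 2 | (2S,3S)-3-hydroxy-2-methyl-2-[2-(2-methyl-1,3-dioxolan-2-yl)ethyl]cyclohexan-1-one | CC2(OCCO2)CC[C@]1(C)C(=O)CCC[C@@H]1O
F3 | step 8 | 3-[(1R,3R)-1,3-dimethyl-2-oxocyclohexyl]propanoic acid | O=C(O)CC[C@@]1(C)CCC[C@@H](C)C1=O
F4 | step 8 | methyl 3-[(1R,3R)-1,3-dimethyl-2-oxocyclohexyl]propanoate | COC(=O)CC[C@@]1(C)CCC[C@@H](C)C1=O
F5 | step 8 | methyl 3-[(1R,3R)-1,3-dimethyl-2-methylidenecyclohexyl]propanoate | COC(=O)CC[C@@]1(C)CCC[C@@H](C)C1=C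
F6 | step 8 | 3-[(1R,3R)-1,3-dimethyl-2-methylidenecyclohexyl]propanal | O=CCC[C@@]1(C)CCC[C@@H](C)C1=C
F7 | step 15 | 2,5-dihydroxy-3-[(2E)-5-((1R,3R)-1,3-dimethyl-2-methylidenecyclohexyl)-3-methylpent-2-en-1-yl]cyclohexa-2,5-diene-1,4-dione | C=C1[C@H](C)CCC[C@]1(C)CC/C(C)=C/CC1=C(O)C(=O)C=C(O)C1=O
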